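**Retrosynthetic overview**

1. Germacrane numbering is used: oxirane C1–C10, C14 = CH2OAc on C10, Z alkene C4=C5, lactone carbinol C6, ring fusion C7, ester carbinol C8, methylene C11=C13, lactone carbonyl C12. The strategy rests on C6, which is the allylic carbinol next to the Z-trisubstituted C4=C5 alkene of the ten-membered ring and also the γ-carbon of the C12 carboxyl of the five-membered lactone.
2. Key disconnection C5–C6 together with O6–C12: a Z-alkenylchromium made from the C5 iodide adds to a C6 aldehyde and the alkoxide acylates the C12 ester in the same flask. Ring order: oxirane first (step 6), then ten-membered carbocycle and lactone together (step 17).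
3. Precursor: C7/C8 come from a syn aldol of a crotonyl imide with the C8 aldehyde (the vinyl group is the latent C6), followed by one-carbon insertion of C11 and alkene cleavage. C1=C10 comes from a Z-selective phosphonate olefination of (4Z)-5-iodo-4-methylpent-4-enal, which is made by carbocupration of propyne.
4. After the closure: α-methylenation (C13), PMB to acetate at O14, desilylation at O8 and esterification with (2S,3S)-2,3-dimethyloxirane-2-carboxylic acid made from angelic acid.

Key step: step 17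

Remark: TBS = tert-butyldimethylsilyl, PMB = 4-methoxybenzyl, and "Ox" = the (2S,3R)-3-[(3Z)-4-iodo-3-methylbut-3-en-1-yl]-2-{[(4-methoxyphenyl)methoxy]methyl}oxiran-2-yl group; the carbinol carbon of diol 27 and C11 of 33 and 34 are assumed to form as epimer mixtures that converge in the next operation, so they are left undefined.

**Route**

Step 1
Reactants: 1 2-(2-bromoethyl)-1,3-dioxolane; 2 propyne
Product: 5 2-[(3Z)-4-iodo-3-methylbut-3-en-1-yl]-1,3-dioxolane, via Grignard reagent 3 (not isolated), via alkenylcopper 4 (not isolated)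
Conditions: Mg, THF, 25 °C; CuBr·SMe2, Et2O/Me2S, −45 °C; propyne, −25 °C; I2, −40 to 0 °C
Reagents that add atoms: iodine, SMILES II
Why: Normant carbocupration adds the alkylcopper syn across propyne with the alkyl group on the internal carbon, so iodinolysis of alkenylcopper 4 with retention should give the Z iodide (chain cis to iodine).

Step 2
Reactants: 5 2-[(3Z)-4-iodo-3-methylbut-3-en-1-yl]-1,3-dioxolane
Product: 6 (4Z)-5-iodo-4-methylpent-4-enal
Conditions: 1 M HCl, THF, 25 °C
Reagents that add atoms: water, SMILES O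
Why: Acid-catalysed acetal hydrolysis releases the C1 aldehyde, and the alkenyl iodide is inert to dilute aqueous acid.

Step 3
Reactants: 7 methyl 2-[bis(2,2,2-trifluoroethoxy)phosphoryl]acetate; 8 tert-butyl(2-iodoethoxy)dimethylsilane
Product: 9 methyl 2-[bis(2,2,2-trifluoroethoxy)phosphoryl]-4-(TBS-oxy)butanoate (racemic)
Conditions: NaH, DMF, 0 to 25 °C, excess of 7
Reagents that add atoms: none
Why: C-alkylation of the stabilised phosphonoacetate anion with a primary iodide (phosphonate alkylation) installs the C9–C8 arm, and the excess of 7 should suppress dialkylation.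

Step 4
Reactants: 6 (4Z)-5-iodo-4-methylpent-4-enal; 9 methyl 2-[bis(2,2,2-trifluoroethoxy)phosphoryl]-4-(TBS-oxy)butanoate
Product: 10 methyl (2Z,6Z)-2-[2-(TBS-oxy)ethyl]-7-iodo-6-methylhepta-2,6-dienoate
Conditions: KN(SiMe3)2, 18-crown-6, THF, −78 °C
Reagents that add atoms: none
Why: Still–Gennari variant of the Horner–Wadsworth–Emmons reaction, in which the electron-poor trifluoroethyl phosphonate and the dissociated potassium ion make elimination fast, so the kinetic Z enoate (ester carbon C14 cis to C2) should dominate.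

Step 5
Reactants: 10 methyl (2Z,6Z)-2-[2-(TBS-oxy)ethyl]-7-iodo-6-methylhepta-2,6-dienoate
Product: 11 (2Z,6Z)-2-[2-(TBS-oxy)ethyl]-7-iodo-6-methylhepta-2,6-dien-1-ol
Conditions: iBu2AlH, CH2Cl2, −78 °C
Reagents that add atoms: none
Why: 1,2-Reduction of the conjugated ester by the aluminium hydride gives the allylic alcohol, and silyl ether and alkenyl iodide are untouched.

Step 6
Reactants: 11 (2Z,6Z)-2-[2-(TBS-oxy)ethyl]-7-iodo-6-methylhepta-2,6-dien-1-ol
Product: 12 [(2S,3R)-2-[2-(TBS-oxy)ethyl]-3-[(3Z)-4-iodo-3-methylbut-3-en-1-yl]oxiran-2-yl]methanol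
Conditions: Ti(OiPr)4 (0.2 equiv), L-(+)-diethyl tartrate (0.24 equiv), tBuOOH, 4 Å MS, CH2Cl2, −20 °C
Reagents that add atoms: tert-butyl hydroperoxide, SMILES CC(C)(C)OO
Why: Sharpless asymmetric epoxidation with the L-(+)-tartrate delivers oxygen to the face that gives the (2S,3R)-oxirane (the sense known for Z-3-substituted allylic alcohols such as nerol), setting C10 (S) and C1 (R), and only the allylic-alcohol alkene is activated, not the alkenyl iodide.

Step 7
Reactants: 12 [(2S,3R)-2-[2-(TBS-oxy)ethyl]-3-[(3Z)-4-iodo-3-methylbut-3-en-1-yl]oxiran-2-yl]methanol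
Product: 13 tert-butyl(2-Ox-ethoxy)dimethylsilane
Conditions: NaH, 4-MeOC6H4CH2Cl, Bu4NI (cat.), DMF, 0 °C
Reagents that add atoms: 4-methoxybenzyl chloride, SMILES COc1ccc(CCl)cc1
Why: Williamson etherification of the primary alkoxide protects O14, and Payne rearrangement onto the fully substituted oxirane carbon should be slow in aprotic medium at 0 °C.

Step 8
Reactants: 13 tert-butyl(2-Ox-ethoxy)dimethylsilane
Product: 14 2-Ox-ethan-1-ol
Conditions: Bu4NF, THF, 0 °C
Reagents that add atoms: none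
Why: Fluoride-induced desilylation frees the primary C8 hydroxyl, and PMB ether, oxirane and alkenyl iodide are stable to it.

Step 9
Reactants: 14 2-Ox-ethan-1-ol
Product: 15 2-Ox-acetaldehyde
Conditions: Dess–Martin periodinane, NaHCO3, CH2Cl2, 0 to 25 °C; used crude at once
Reagents that add atoms: none
Why: Dess–Martin oxidation under bicarbonate buffering gives the β,γ-epoxy aldehyde without the amine base that would trigger β-elimination of the oxirane.

Step 10
Reactants: 16 (4S)-4-benzyl-1,3-oxazolidin-2-one; 17 (2E)-but-2-enoyl chloride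
Product: 18 (4S)-4-benzyl-3-[(2E)-but-2-enoyl]-1,3-oxazolidin-2-one
Conditions: n-BuLi, THF, −78 °C
Reagents that add atoms: none
Why: N-Acylation of the lithiated oxazolidinone with the acid chloride is the standard imide synthesis.

Step 11
Reactants: 15 2-Ox-acetaldehyde; 18 (4S)-4-benzyl-3-[(2E)-but-2-enoyl]-1,3-oxazolidin-2-one
Product: 20 (4S)-4-benzyl-3-[(2S,3R)-2-ethenyl-3-hydroxy-4-Ox-butanoyl]-1,3-oxazolidin-2-one, via boron dienolate 19 (not isolated)
Conditions: Bu2BOTf, Et3N, CH2Cl2, −78 to 0 °C; 15, −78 to −20 °C; pH 7 buffer, MeOH, H2O2, 0 °C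
Reagents that add atoms: none
Why: Evans syn aldol, in which the Z(O) boron dienolate 19 reacts at its α-carbon through a Zimmerman–Traxler chair on the face away from the benzyl group, sets C7 and C8 as the (2S,3R) pair with the vinyl group (latent C6) syn to O8, and the preformed enolate should add at −78 °C faster than the aldehyde enolises.

Step 12
Reactants: 20 (4S)-4-benzyl-3-[(2S,3R)-2-ethenyl-3-hydroxy-4-Ox-butanoyl]-1,3-oxazolidin-2-one
Product: 21 (4S)-4-benzyl-3-[(2S,3R)-2-ethenyl-3-(TBS-oxy)-4-Ox-butanoyl]-1,3-oxazolidin-2-one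
Conditions: TBSOTf, 2,6-lutidine, CH2Cl2, −78 °C
Reagents that add atoms: tert-butyldimethylsilyl trifluoromethanesulfonate, SMILES CC(C)(C)[Si](C)(C)OS(=O)(=O)C(F)(F)F
Why: Silylation of the secondary alcohol with the silyl triflate protects O8 before any ester exists that the free hydroxyl could attack.

Step 13
Reactants: 21 (4S)-4-benzyl-3-[(2S,3R)-2-ethenyl-3-(TBS-oxy)-4-Ox-butanoyl]-1,3-oxazolidin-2-one
Product: 22 (2S,3R)-2-ethenyl-3-(TBS-oxy)-4-Ox-butanoic acid
Conditions: LiOH, H2O2, THF/H2O (3:1), 0 °C; Na2SO3; 0.5 M HCl to pH 4, 0 °C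
Reagents that add atoms: hydrogen peroxide, SMILES OO
Why: Hydroperoxide attacks the exocyclic imide carbonyl selectively (auxiliary removal with lithium hydroperoxide) without epimerising C7, and the auxiliary is recovered.

Step 14
Reactants: 22 (2S,3R)-2-ethenyl-3-(TBS-oxy)-4-Ox-butanoic acid
Product: 24 (3S,4R)-1-diazo-3-ethenyl-4-(TBS-oxy)-5-Ox-pentan-2-one, via mixed anhydride 23 (not isolated)
Conditions: i-BuOCOCl, Et3N, THF, −20 °C; CH2N2, Et2O, 0 °C
Reagents that add atoms: diazomethane, SMILES C=[N+]=[N-]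
Why: First half of the Arndt–Eistert homologation, in which the mixed carbonic anhydride 23 acylates diazomethane under non-epimerising conditions.

Step 15
Reactants: 24 (3S,4R)-1-diazo-3-ethenyl-4-(TBS-oxy)-5-Ox-pentan-2-one
Product: 26 methyl (3S,4R)-3-ethenyl-4-(TBS-oxy)-5-Ox-pentanoate, via ketene 25 (not isolated)
Conditions: PhCO2Ag (0.1 equiv), Et3N, MeOH/THF, 25 °C, dark
Reagents that add atoms: methanol, SMILES CO
Why: Silver-catalysed Wolff rearrangement moves C7 with retention of configuration to give ketene 25, which methanol traps as the C11–C12 methyl ester, and silver instead of copper is chosen to avoid the vinylogous pathway open to β,γ-unsaturated diazoketones.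

Step 16
Reactants: 26 methyl (3S,4R)-3-ethenyl-4-(TBS-oxy)-5-Ox-pentanoate
Product: 28 methyl (3R,4R)-3-formyl-4-(TBS-oxy)-5-Ox-pentanoate, via diol 27 (not isolated)
Conditions: K2OsO4·2H2O (2 mol %), NaIO4, 2,6-lutidine, dioxane/H2O (3:1), 25 °C
Reagents that add atoms: sodium periodate, SMILES [Na+].[O-]I(=O)(=O)=O
Why: Lemieux–Johnson oxidation should take the monosubstituted vinyl group in preference to the electron-poor trisubstituted alkenyl iodide, and periodate cleaves diol 27 as it forms, so its C6 hydroxyl has no time to lactonise onto the C12 ester and C7 is not touched.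

Step 17
Reactants: 28 methyl (3R,4R)-3-formyl-4-(TBS-oxy)-5-Ox-pentanoate
Product: 31 (1R,6R,7S,8R,10S)-1,10-epoxy-8-(TBS-oxy)-14-(PMB-oxy)-13-norgermacr-4Z-en-6,12-olide, via alkenylchromium species 29 (not isolated), via chromium alkoxide 30 (not isolated)
Conditions: CrCl2 (10 equiv), NiCl2 (0.1 equiv), degassed DMSO/THF (3:1), 28 added over 12 h (final 0.003 M), 25 °C; then 40 °C; aq. NH4Cl
Reagents that add atoms: none
Why: CrCl2 reduces NiCl2 to zerovalent nickel, which inserts into the C5–I bond, and transmetalation gives the trivalent alkenylchromium species 29 with retention of the Z geometry, which adds to the C6 aldehyde (Nozaki–Hiyama–Kishi reaction, closest known type: medium-ring closure of alkenyl iodide aldehydes). The ten-membered carbocycle closes end to end by 10-exo-trig attack of C5 on the aldehyde carbon, helped by high dilution and by the Z alkene and the oxirane, which bend the chain. The chromium alkoxide 30 then closes the five-membered lactone by 5-exo-trig attack of O6 on the C12 methyl ester with loss of methoxide, the known spontaneous lactonisation of γ-oxido esters. The one new stereocentre, C6, is controlled by C7: Felkin–Anh attack anti to the branched C8 substituent, reinforced by the 1,3-anti preference of the C8 silyloxy group, should give the 6R alkoxide, whose lactone is trans-fused (H6 and H7 trans). The step needs chemoselectivity and retention of alkene geometry, secured by the non-basic organochromium reagent that tolerates oxirane, silyl ether, PMB ether and ester, and it needs C6 diastereoselection, secured by the anti C7/C8 stereodiad of 28.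

Step 18
Reactants: 31 (1R,6R,7S,8R,10S)-1,10-epoxy-8-(TBS-oxy)-14-(PMB-oxy)-13-norgermacr-4Z-en-6,12-olide
Product: 33 11-[(dimethylamino)methyl] derivative of 31 (both C11 epimers), via lithium enolate 32 (not isolated)
Conditions: LiN(iPr)2, THF, −78 °C; CH2=NMe2+ I−, −78 to 0 °C
Reagents that add atoms: dimethyl(methylidene)ammonium iodide, SMILES C=[N+](C)C.[I-]
Why: The kinetic lithium enolate 32 of the lactone is aminomethylated by the iminium salt (Mannich reaction), no leaving group sits β to C11 so the enolate should be stable at −78 °C, and the C11 configuration is irrelevant.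

Step 19
Reactants: 33 11-[(dimethylamino)methyl] derivative of 31
Product: 35 (1R,6R,7S,8R,10S)-1,10-epoxy-8-(TBS-oxy)-14-(PMB-oxy)germacra-4Z,11(13)-dien-6,12-olide, via ammonium iodide 34 (not isolated)
Conditions: MeI, MeOH, 25 °C; then NaHCO3 (aq), CH2Cl2, 25 °C
Reagents that add atoms: none
Why: Exhaustive N-methylation to ammonium salt 34 and base-induced β-elimination (Hofmann-type) install the exocyclic C11=C13 methylene.

Step 20
Reactants: 35 (1R,6R,7S,8R,10S)-1,10-epoxy-8-(TBS-oxy)-14-(PMB-oxy)germacra-4Z,11(13)-dien-6,12-olide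
Product: 36 (1R,6R,7S,8R,10S)-1,10-epoxy-14-hydroxy-8-(TBS-oxy)germacra-4Z,11(13)-dien-6,12-olide
Conditions: DDQ, CH2Cl2/pH 7 buffer (10:1), 0 °C
Reagents that add atoms: none
Why: Oxidative PMB cleavage by DDQ through the benzylic oxocarbenium ion frees O14, and silyl ether, oxirane and methylene lactone are not oxidised.

Step 21
Reactants: 36 (1R,6R,7S,8R,10S)-1,10-epoxy-14-hydroxy-8-(TBS-oxy)germacra-4Z,11(13)-dien-6,12-olide
Product: 37 (1R,6R,7S,8R,10S)-14-acetoxy-1,10-epoxy-8-(TBS-oxy)germacra-4Z,11(13)-dien-6,12-olide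
Conditions: Ac2O, pyridine, DMAP (cat.), CH2Cl2, 0 °C
Reagents that add atoms: acetic anhydride, SMILES CC(=O)OC(C)=O
Why: DMAP-catalysed acetylation of the primary C14 alcohol.

Step 22
Reactants: 37 (1R,6R,7S,8R,10S)-14-acetoxy-1,10-epoxy-8-(TBS-oxy)germacra-4Z,11(13)-dien-6,12-olide
Product: 38 (1R,6R,7R,8R,10S)-14-acetoxy-1,10-epoxy-8-hydroxygermacra-4Z,11(13)-dien-6,12-olide
Conditions: HF·pyridine, pyridine, THF, 0 to 25 °C
Reagents that add atoms: none
Why: Fluoride-mediated desilylation under buffered, slightly acidic conditions is chosen so that acetate, oxirane and methylene lactone survive and no alkoxide forms that could move the lactone to O8.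

Step 23
Reactants: 39 angelic acid
Product: 40 (2Z)-2-methylbut-2-en-1-ol
Conditions: LiAlH4, Et2O, 0 °C
Reagents that add atoms: none
Why: Hydride reduction of the acid gives the allylic alcohol, and the Z alkene should be neither reduced nor isomerised at 0 °C.

Step 24
Reactants: 40 (2Z)-2-methylbut-2-en-1-ol
Product: 41 [(2R,3S)-2,3-dimethyloxiran-2-yl]methanol
Conditions: Ti(OiPr)4 (0.1 equiv), D-(−)-diethyl tartrate (0.12 equiv), tBuOOH, 4 Å MS, CH2Cl2, −20 °C
Reagents that add atoms: tert-butyl hydroperoxide, SMILES CC(C)(C)OO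
Why: Sharpless asymmetric epoxidation with the D-(−)-tartrate delivers oxygen to the face opposite to that used in step 6 and should give the (2R,3S)-epoxy alcohol.

Step 25
Reactants: 41 [(2R,3S)-2,3-dimethyloxiran-2-yl]methanol
Product: 42 (2S,3S)-2,3-dimethyloxirane-2-carboxylic acid
Conditions: TEMPO (0.2 equiv), PhI(OAc)2, MeCN/H2O (1:1), 25 °C
Reagents that add atoms: water, SMILES O
Why: Oxoammonium oxidation of the primary alcohol through the aldehyde hydrate gives the acid, which only renumbers C2 to S without touching either stereocentre.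

Step 26
Reactants: 38 (1R,6R,7R,8R,10S)-14-acetoxy-1,10-epoxy-8-hydroxygermacra-4Z,11(13)-dien-6,12-olide; 42 (2S,3S)-2,3-dimethyloxirane-2-carboxylic acid
Product: 44 (1R,6R,7R,8R,10S)-14-acetoxy-1,10-epoxy-8-{[(2S,3S)-2,3-dimethyloxirane-2-carbonyl]oxy}germacra-4Z,11(13)-dien-6,12-olide, via mixed anhydride 43 (not isolated)
Conditions: 2,4,6-Cl3C6H2COCl, Et3N, THF, 25 °C; then 38, DMAP, toluene, 25 °C
Reagents that add atoms: none
Why: Yamaguchi esterification, in which mixed anhydride 43 is attacked at the epoxy acyl carbon by DMAP and then by the C8 hydroxyl, and the epoxy acid cannot isomerise as an angelate would.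

**Compound list**

1 | 2-(2-bromoethyl)-1,3-dioxolane | BrCCC1OCCO1 | starting material
2 | propyne | CC#C | starting material
3 | [2-(1,3-dioxolan-2-yl)ethyl]magnesium bromide | Br[Mg]CCC1OCCO1 | intermediate
4 | [(1Z)-4-(1,3-dioxolan-2-yl)-2-methylbut-1-en-1-yl]copper | [Cu]/C=C(/C)CCC1OCCO1 | intermediate
5 | 2-[(3Z)-4-iodo-3-methylbut-3-en-1-yl]-1,3-dioxolane | I/C=C(/C)CCC1OCCO1 | intermediate
6 | (4Z)-5-iodo-4-methylpent-4-enal | O=CCC/C(C)=C\I | intermediate
7 | methyl 2-[bis(2,2,2-trifluoroethoxy)phosphoryl]acetate | COC(=O)CP(=O)(OCC(F)(F)F)OCC(F)(F)F | starting material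
8 | tert-butyl(2-iodoethoxy)dimethylsilane | CC(C)(C)[Si](C)(C)OCCI | starting material
9 | methyl 2-[bis(2,2,2-trifluoroethoxy)phosphoryl]-4-[(tert-butyldimethylsilyl)oxy]butanoate (racemic) | COC(=O)C(CCO[Si](C)(C)C(C)(C)C)P(=O)(OCC(F)(F)F)OCC(F)(F)F | intermediate
10 | methyl (2Z,6Z)-2-{2-[(tert-butyldimethylsilyl)oxy]ethyl}-7-iodo-6-methylhepta-2,6-dienoate | COC(=O)/C(CCO[Si](C)(C)C(C)(C)C)=C\CC/C(C)=C\I | intermediate
11 | (2Z,6Z)-2-{2-[(tert-butyldimethylsilyl)oxy]ethyl}-7-iodo-6-methylhepta-2,6-dien-1-ol | OC/C(CCO[Si](C)(C)C(C)(C)C)=C\CC/C(C)=C\I | intermediate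
12 | [(2S,3R)-2-{2-[(tert-butyldimethylsilyl)oxy]ethyl}-3-[(3Z)-4-iodo-3-methylbut-3-en-1-yl]oxiran-2-yl]methanol | CC(C)(C)[Si](C)(C)OCC[C@@]1(CO)O[C@@H]1CC/C(C)=C\I | intermediate
13 | tert-butyl(2-Ox-ethoxy)dimethylsilane (PMB ether of 12) | CC(C)(C)[Si](C)(C)OCC[C@@]1(COCc2ccc(OC)cc2)O[C@@H]1CC/C(C)=C\I | intermediate
14 | 2-Ox-ethan-1-ol | OCC[C@@]1(COCc2ccc(OC)cc2)O[C@@H]1CC/C(C)=C\I | intermediate
15 | 2-Ox-acetaldehyde | O=CC[C@@]1(COCc2ccc(OC)cc2)O[C@@H]1CC/C(C)=C\I | intermediate
16 | (4S)-4-benzyl-1,3-oxazolidin-2-one | O=C1N[C@@H](Cc2ccccc2)CO1 | starting material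
17 | (2E)-but-2-enoyl chloride | C/C=C/C(Cl)=O | starting material
18 | (4S)-4-benzyl-3-[(2E)-but-2-enoyl]-1,3-oxazolidin-2-one | C/C=C/C(=O)N1[C@@H](Cc2ccccc2)COC1=O | intermediate
19 | (4S)-4-benzyl-3-[(1Z)-1-(dibutylboranyloxy)buta-1,3-dien-1-yl]-1,3-oxazolidin-2-one | CCCCB(CCCC)O/C(=C\C=C)N1[C@@H](Cc2ccccc2)COC1=O | intermediate
20 | (4S)-4-benzyl-3-[(2S,3R)-2-ethenyl-3-hydroxy-4-Ox-butanoyl]-1,3-oxazolidin-2-one | O=C(N1[C@@H](Cc2ccccc2)COC1=O)[C@@H](C=C)[C@H](O)C[C@@]3(COCc4ccc(OC)cc4)O[C@@H]3CC/C(C)=C\I | intermediate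
21 | (4S)-4-benzyl-3-[(2S,3R)-2-ethenyl-3-(TBS-oxy)-4-Ox-butanoyl]-1,3-oxazolidin-2-one | O=C(N1[C@@H](Cc2ccccc2)COC1=O)[C@@H](C=C)[C@H](O[Si](C)(C)C(C)(C)C)C[C@@]3(COCc4ccc(OC)cc4)O[C@@H]3CC/C(C)=C\I | intermediate
22 | (2S,3R)-2-ethenyl-3-(TBS-oxy)-4-Ox-butanoic acid | OC(=O)[C@@H](C=C)[C@H](O[Si](C)(C)C(C)(C)C)C[C@@]1(COCc2ccc(OC)cc2)O[C@@H]1CC/C(C)=C\I | intermediate
23 | isobutyl carbonic mixed anhydride of 22 | CC(C)COC(=O)OC(=O)[C@@H](C=C)[C@H](O[Si](C)(C)C(C)(C)C)C[C@@]1(COCc2ccc(OC)cc2)O[C@@H]1CC/C(C)=C\I | intermediate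
24 | (3S,4R)-1-diazo-3-ethenyl-4-(TBS-oxy)-5-Ox-pentan-2-one | [N-]=[N+]=CC(=O)[C@@H](C=C)[C@H](O[Si](C)(C)C(C)(C)C)C[C@@]1(COCc2ccc(OC)cc2)O[C@@H]1CC/C(C)=C\I | intermediate
25 | ketene from 24 after loss of N2 and 1,2-shift of C7 (C7 and C8 as in 24) | O=C=C[C@@H](C=C)[C@H](O[Si](C)(C)C(C)(C)C)C[C@@]1(COCc2ccc(OC)cc2)O[C@@H]1CC/C(C)=C\I | intermediate
26 | methyl (3S,4R)-3-ethenyl-4-(TBS-oxy)-5-Ox-pentanoate | COC(=O)C[C@@H](C=C)[C@H](O[Si](C)(C)C(C)(C)C)C[C@@]1(COCc2ccc(OC)cc2)O[C@@H]1CC/C(C)=C\I | intermediate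
27 | 1,2-diol from the vinyl group of 26 (both carbinol epimers; C7 and C8 as in 26) | COC(=O)C[C@@H](C(O)CO)[C@H](O[Si](C)(C)C(C)(C)C)C[C@@]1(COCc2ccc(OC)cc2)O[C@@H]1CC/C(C)=C\I | intermediate
28 | methyl (3R,4R)-3-formyl-4-(TBS-oxy)-5-Ox-pentanoate (key-step precursor) | COC(=O)C[C@@H](C=O)[C@H](O[Si](C)(C)C(C)(C)C)C[C@@]1(COCc2ccc(OC)cc2)O[C@@H]1CC/C(C)=C\I | intermediate
29 | alkenylchromium dichloride from 28 (C5–CrCl2 in place of C5–I; Z retained) | COC(=O)C[C@@H](C=O)[C@H](O[Si](C)(C)C(C)(C)C)C[C@@]1(COCc2ccc(OC)cc2)O[C@@H]1CC/C(C)=C\[Cr](Cl)Cl | intermediate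
30 | O6-chromium dichloride alkoxide of the ten-membered 6R hydroxy ester (C5–C6 closed; C12 still the methyl ester) | COC(=O)C[C@H]1[C@H](O[Cr](Cl)Cl)/C=C(/C)CC[C@H]2O[C@]2(COCc3ccc(OC)cc3)C[C@H]1O[Si](C)(C)C(C)(C)C | intermediate
31 | (1R,6R,7S,8R,10S)-1,10-epoxy-8-(TBS-oxy)-14-(PMB-oxy)-13-norgermacr-4Z-en-6,12-olide (trans-fused lactone; C11 = CH2) | O=C1O[C@@H]2/C=C(/C)CC[C@H]3O[C@]3(COCc4ccc(OC)cc4)C[C@@H](O[Si](C)(C)C(C)(C)C)[C@H]2C1 | intermediate
32 | lithium enolate of 31 (C11=C12–OLi) | [Li]OC1=C[C@H]2[C@H](O1)/C=C(/C)CC[C@H]3O[C@]3(COCc4ccc(OC)cc4)C[C@H]2O[Si](C)(C)C(C)(C)C | intermediate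
33 | 11-[(dimethylamino)methyl] derivative of 31 (both C11 epimers) | CN(C)CC1C(=O)O[C@@H]2/C=C(/C)CC[C@H]3O[C@]3(COCc4ccc(OC)cc4)C[C@@H](O[Si](C)(C)C(C)(C)C)[C@@H]12 | intermediate
34 | trimethylammonium iodide from 33 | C[N+](C)(C)CC1C(=O)O[C@@H]2/C=C(/C)CC[C@H]3O[C@]3(COCc4ccc(OC)cc4)C[C@@H](O[Si](C)(C)C(C)(C)C)[C@@H]12.[I-] | intermediate
35 | (1R,6R,7S,8R,10S)-1,10-epoxy-8-(TBS-oxy)-14-(PMB-oxy)germacra-4Z,11(13)-dien-6,12-olide | C=C1C(=O)O[C@@H]2/C=C(/C)CC[C@H]3O[C@]3(COCc4ccc(OC)cc4)C[C@@H](O[Si](C)(C)C(C)(C)C)[C@@H]12 | intermediate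
36 | (1R,6R,7S,8R,10S)-1,10-epoxy-14-hydroxy-8-(TBS-oxy)germacra-4Z,11(13)-dien-6,12-olide | C=C1C(=O)O[C@@H]2/C=C(/C)CC[C@H]3O[C@]3(CO)C[C@@H](O[Si](C)(C)C(C)(C)C)[C@@H]12 | intermediate
37 | (1R,6R,7S,8R,10S)-14-acetoxy-1,10-epoxy-8-(TBS-oxy)germacra-4Z,11(13)-dien-6,12-olide | C=C1C(=O)O[C@@H]2/C=C(/C)CC[C@H]3O[C@]3(COC(C)=O)C[C@@H](O[Si](C)(C)C(C)(C)C)[C@@H]12 | intermediate
38 | (1R,6R,7R,8R,10S)-14-acetoxy-1,10-epoxy-8-hydroxygermacra-4Z,11(13)-dien-6,12-olide | C=C1C(=O)O[C@@H]2/C=C(/C)CC[C@H]3O[C@]3(COC(C)=O)C[C@@H](O)[C@@H]12 | intermediate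
39 | angelic acid, (2Z)-2-methylbut-2-enoic acid | C/C=C(/C)C(=O)O | starting material
40 | (2Z)-2-methylbut-2-en-1-ol | C/C=C(/C)CO | intermediate
41 | [(2R,3S)-2,3-dimethyloxiran-2-yl]methanol | OC[C@@]1(C)O[C@H]1C | intermediate
42 | (2S,3S)-2,3-dimethyloxirane-2-carboxylic acid | OC(=O)[C@@]1(C)O[C@H]1C | intermediate
43 | 2,4,6-trichlorobenzoic mixed anhydride of 42 | O=C(OC(=O)c1c(Cl)cc(Cl)cc1Cl)[C@@]1(C)O[C@H]1C | intermediate
44 | (1R,6R,7R,8R,10S)-14-acetoxy-1,10-epoxy-8-{[(2S,3S)-2,3-dimethyloxirane-2-carbonyl]oxy}germacra-4Z,11(13)-dien-6,12-olide (CNP0232260.1) | C=C1C(=O)O[C@@H]2/C=C(/C)CC[C@H]3O[C@]3(COC(C)=O)C[C@@H](OC(=O)[C@@]3(C)O[C@H]3C)[C@@H]12 | target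

**Step count and risks**

Total step count: 26. Longest linear sequence: 21 steps (steps 1, 2, 4–9, 11–22 and 26); steps 3, 10 and 23–25 are side branches.

Steps most likely to fail:

1. Step 17. The folded chain may present the other face of the C6 aldehyde to the alkenylchromium, so that Felkin control is lost and the 6S alkoxide forms and lactonises to the cis-fused lactone; intermolecular coupling can also compete with the ten-membered closure. The fallback sets C6 by an invertive lactonisation instead of by the addition. It sets out from 28: the same closure is run, and the cis-fused 6-epi lactone F1 is saponified (LiOH, THF/H2O) to the 6S hydroxy acid F2. F2 is then closed under Mitsunobu conditions (PPh3, diisopropyl azodicarboxylate, toluene), in which the carboxylate displaces the activated allylic C6 hydroxyl with inversion. This comes back to the route at 31.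

2. Step 11. The β,γ-epoxy aldehyde 15 may be deprotonated at C9 by the amine and boron enolate system and lose the oxirane by β-elimination faster than it is attacked at C8, or traces of free boron triflate may open the oxirane. The fallback replaces the enolate aldol by a neutral allylboration and so also avoids the homologation. It sets out from 15: the tartrate-modified (E)-allylboronate methyl (3E)-5-[(4R,5R)-4,5-bis(propan-2-yloxycarbonyl)-1,3,2-dioxaborolan-2-yl]pent-3-enoate (4 Å MS, toluene, −78 °C) should add through the chair transition state to the Si face of the aldehyde and give the anti homoallylic alcohol methyl (3S,4R)-3-ethenyl-4-hydroxy-5-Ox-pentanoate F3. F3 is silylated at once (TBSOTf, 2,6-lutidine, −78 °C), before its hydroxyl can attack the ester. This comes back to the route at 26.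

3. Step 18. The strong amide base may, besides forming the C11 enolate, isomerise the oxirane to an allylic alcohol by deprotonation next to it, or the enolate may be alkylated twice. The fallback replaces enolate alkylation by a thermal condensation. It sets out from 31: tert-butoxybis(dimethylamino)methane (toluene, 80 °C) should give the (E)-11-[(dimethylamino)methylidene] lactone F4. 1,4-Reduction of F4 with iBu2AlH (THF, −78 °C) and loss of dimethylamine on mildly acidic work-up should give the α-methylene lactone directly. This comes back to the route at 35.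

Further compounds
F1 | step 17 | (1R,6S,7S,8R,10S)-1,10-epoxy-8-(TBS-oxy)-14-(PMB-oxy)-13-norgermacr-4Z-en-6,12-olide (6-epimer of 31; cis-fused lactone) | O=C1O[C@H]2/C=C(/C)CC[C@H]3O[C@]3(COCc4ccc(OC)cc4)C[C@@H](O[Si](C)(C)C(C)(C)C)[C@H]2C1
F2 | step 17 | 6S hydroxy acid from opening the lactone of F1 (free C6 hydroxyl and C12 carboxylic acid) | OC(=O)C[C@H]1[C@@H](O)/C=C(/C)CC[C@H]2O[C@]2(COCc3ccc(OC)cc3)C[C@H]1O[Si](C)(C)C(C)(C)C
F3 | step 11 | methyl (3S,4R)-3-ethenyl-4-hydroxy-5-Ox-pentanoate | COC(=O)C[C@@H](C=C)[C@H](O)C[C@@]1(COCc2ccc(OC)cc2)O[C@@H]1CC/C(C)=C\I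
F4 | step 18 | (E)-11-[(dimethylamino)methylidene] derivative of 31 | O=C1O[C@@H]2/C=C(/C)CC[C@H]3O[C@]3(COCc4ccc(OC)cc4)C[C@@H](O[Si](C)(C)C(C)(C)C)[C@H]2/C1=C\N(C)C
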